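**Plan**

- Numbering: the side chain runs from the ketone carbon C1 to the isopropylidene carbon C7. The retrosynthesis cuts C1–aryl (aryllithium plus aldehyde) and C6=C7 (Wittig), then joins C1 and C6 as a ring double bond and cuts C2–C3 and C4–C5 (Diels–Alder).
- Enabling feature: C3 carries the arms C2–C1 and C4–C5–C6, so C1–C6 are six carbons that form a cyclohex-3-ene once C1 and C6 are linked as C1=C6. Both are sp2 carbons in the target, so cleaving that ring alkene returns them as carbonyl carbons; the C3 hydroxyl sits where a formyl group can be exchanged for oxygen.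
- Forward: the only ring built is this sacrificial cyclohexene (step 1). Peracid turns CHO into O–CHO and the alkene into an epoxide, and hydrolysis and periodate open the ring.
- The tertiary hydroxyl then masks C6 as a five-membered lactol, C1 takes the aryllithium, C6 takes the ylide, and oxidation at C1 and removal of the phenol acetals finish the chain.
- Stereochemistry: the single stereocentre C3 is set in step 1 by the chiral boron Lewis acid choosing the enantioface of methacrolein. It passes through the Baeyer–Villiger step with retention, and its C–O bond is never broken afterwards.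

Key step: step 1

Assumption: the (S)-prolinol-derived oxazaborolidinium ion (neutral precursor Cc1ccccc1B1OC(c2ccccc2)(c2ccccc2)[C@@H]2CCCN12) is taken to leave the α-Re face of bound methacrolein open, as for other 2-substituted acroleins. If the sense proved opposite, the (R)-derived catalyst would be used and nothing else would change.

Remark: stereocentres that are destroyed later (epoxide carbons, diol carbons, lactol carbon, C1 carbinol) are carried as mixtures and written without configuration.

**Route**

Step 1
Reactants: 1 buta-1,3-diene; 2 methacrolein (2-methylprop-2-enal)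
Product: 3 (1S)-1-methylcyclohex-3-ene-1-carbaldehyde
Conditions: (S)-tetrahydro-1-(2-methylphenyl)-3,3-diphenyl-1H,3H-pyrrolo[1,2-c][1,3,2]oxazaborole (15 mol %), (CF3SO2)2NH (13 mol %), 1 (5 equiv), CH2Cl2, −78 to −40 °C; Et3N quench
Reagents that add atoms: none
Why: The N-protonated oxazaborolidine binds the formyl oxygen of 2, a formyl C–H···O contact to the ring oxygen holds the s-trans enal over one aryl group of the catalyst, and the activated enal takes up the diene in a concerted, asynchronous [4+2] addition in which the bond to the β-carbon (C4–C5) runs ahead of the bond to the α-carbon (C2–C3). The closest known reaction type is the Diels–Alder addition of 2-substituted acroleins to simple acyclic dienes catalysed by triflimide-activated B-aryl oxazaborolidines from diphenylprolinol. The one ring, cyclohexene C1–C6, closes by suprafacial [4π+2π] cycloaddition that forms both σ bonds in one step and leaves the new double bond at C1=C6. The quaternary stereocentre C3 is controlled by the catalyst alone, which screens one face of the bound enal so that the diene reaches the α-carbon from its Re face and the (S)-aldehyde results. Only enantioface selectivity is needed, because unsubstituted butadiene is symmetric: there is no regiochemical choice, and endo and exo approach to a given face give the same product. The α-methyl, β-unsubstituted enal is among the most reactive dienophiles for this catalyst class, which should offset the low reactivity of the unactivated diene.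

Step 2
Reactants: 3 (1S)-1-methylcyclohex-3-ene-1-carbaldehyde
Product: 5 (3S)-3-methyl-7-oxabicyclo[4.1.0]heptan-3-yl formate (both epoxide diastereomers), via epoxy aldehyde 4 (not isolated)
Conditions: mCPBA (2.5 equiv), CH2Cl2, 0 °C to rt; aq Na2SO3/NaHCO3 wash
Reagents that add atoms: 3-chloroperbenzoic acid (mCPBA), OOC(=O)c1cccc(Cl)c1
Why: Prilezhaev epoxidation of the cis ring alkene comes first and is followed by Baeyer–Villiger oxidation of the α-quaternary aldehyde, in which the tertiary ring carbon migrates in preference to hydride and with retention, so the C3 configuration passes unchanged into the C3–O bond; the facial mixture at the epoxide is irrelevant because C1 and C6 become carbonyl carbons in step 4.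

Step 3
Reactants: 5 (3S)-3-methyl-7-oxabicyclo[4.1.0]heptan-3-yl formate
Product: 7 (4S)-4-methylcyclohexane-1,2,4-triol (diol diastereomers), via diol formate 6 (not isolated)
Conditions: H2SO4 (0.1 equiv), THF/H2O 3:1, 0 °C to rt; K2CO3 (0.3 equiv), concentrate; MeOH, rt; filter through silica
Reagents that add atoms: water, O
Why: Acid-catalysed hydrolytic opening of the epoxide is done while the tertiary oxygen is still formylated, so that it cannot attack the protonated epoxide across the ring, and the formate is then removed by base-catalysed methanolysis, an acyl–oxygen cleavage that leaves the C3–O bond and the stereocentre untouched.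

Step 4
Reactants: 7 (4S)-4-methylcyclohexane-1,2,4-triol
Product: 9 2-[(2S)-5-hydroxy-2-methyloxolan-2-yl]acetaldehyde (lactol epimers), via hydroxy dialdehyde 8 (not isolated)
Conditions: NaIO4/SiO2 (wet, 1.5 equiv), CH2Cl2, rt; filter, concentrate, dry by toluene azeotrope
Reagents that add atoms: none
Why: Malaprade glycol cleavage of the C1–C6 diol gives the 3-hydroxy dialdehyde, whose tertiary hydroxyl can reach C6 through a five-membered ring but C1 only through a four-membered one, so C6 is masked as the lactol and C1 stays an aldehyde (free or as its internal hemiacetal with the lactol hydroxyl); the supported reagent avoids an aqueous extraction of this small polar product.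

Step 5
Reactants: 10 2,5-dibromobenzene-1,4-diol (2,5-dibromohydroquinone)
Product: 11 1,4-dibromo-2,5-bis(methoxymethoxy)benzene
Conditions: NaH (2.4 equiv), MOMCl (2.6 equiv), DMF, 0 °C to rt
Reagents that add atoms: chloromethyl methyl ether (MOMCl), COCCl
Why: Williamson etherification of the two phenoxides gives acetals that tolerate organolithium and ylide bases, stabilise the ortho aryllithium by chelation and cannot undergo the oxygen-to-carbon migration that an ortho-lithiated aryl silyl ether would suffer.

Step 6
Reactants: 9 2-[(2S)-5-hydroxy-2-methyloxolan-2-yl]acetaldehyde; 11 1,4-dibromo-2,5-bis(methoxymethoxy)benzene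
Product: 13 1-[4-bromo-2,5-bis(methoxymethoxy)phenyl]-2-[(2S)-5-hydroxy-2-methyloxolan-2-yl]ethan-1-ol (carbinol and lactol epimers), via aryllithium 12 (not isolated)
Conditions: 11 (2.4 equiv), n-BuLi (2.3 equiv), THF, −78 °C; then 9, −78 °C; sat. aq NH4Cl at −78 °C
Reagents that add atoms: none
Why: Bromine–lithium exchange at one of the two equivalent C–Br bonds gives the chelated aryllithium, of which one equivalent deprotonates the lactol (or internal hemiacetal) hydroxyl to a lithium lactolate that should stay closed at −78 °C, as the tetrahedral adducts of aryllithiums and lactones do, while a second equivalent undergoes 1,2-addition to the C1 aldehyde; the new carbinol centre is uncontrolled and is removed in step 8.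

Step 7
Reactants: 13 1-[4-bromo-2,5-bis(methoxymethoxy)phenyl]-2-[(2S)-5-hydroxy-2-methyloxolan-2-yl]ethan-1-ol; 14 isopropyltriphenylphosphonium iodide
Product: 16 (3S)-1-[4-bromo-2,5-bis(methoxymethoxy)phenyl]-3,7-dimethyloct-6-ene-1,3-diol (C1 epimers), via phosphorus ylide 15 (not isolated)
Conditions: 14 (4.2 equiv), n-BuLi (4.0 equiv), THF, 0 °C; then 13, 0 °C to rt
Reagents that add atoms: none
Why: Wittig olefination of a lactol through its open hydroxy-aldehyde form with a non-stabilised ylide, used in excess because the two hydroxyls consume two equivalents as base; it is placed before the oxidation so that no β-hydroxy ketone meets strong base (retro-aldol), and the phosphonium salt is kept in slight excess over n-BuLi so that no alkyllithium is left to attack the aryl bromide.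

Step 8
Reactants: 16 (3S)-1-[4-bromo-2,5-bis(methoxymethoxy)phenyl]-3,7-dimethyloct-6-ene-1,3-diol
Product: 17 (3S)-1-[4-bromo-2,5-bis(methoxymethoxy)phenyl]-3-hydroxy-3,7-dimethyloct-6-en-1-one
Conditions: Dess–Martin periodinane (1.3 equiv), CH2Cl2, 0 °C to rt
Reagents that add atoms: none
Why: Dess–Martin oxidation converts the secondary benzylic alcohol into the aryl ketone under near-neutral conditions in which the tertiary C3 hydroxyl cannot be oxidised, the trisubstituted alkene is inert and the aldol-type product is not exposed to base.

Step 9
Reactants: 17 (3S)-1-[4-bromo-2,5-bis(methoxymethoxy)phenyl]-3-hydroxy-3,7-dimethyloct-6-en-1-one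
Product: 18 (3S)-1-(4-bromo-2,5-dihydroxyphenyl)-3-hydroxy-3,7-dimethyloct-6-en-1-one
Conditions: HCl (0.5 M in MeOH), 0 °C to rt, argon
Reagents that add atoms: none
Why: Acid-catalysed acetal exchange with methanol frees both phenols while dimethoxymethane is formed, and dilute acid at or below room temperature is chosen so that the tertiary β-hydroxy ketone is not dehydrated and the trisubstituted alkene is not protonated.

**Compound list**

1 | buta-1,3-diene | C=CC=C | starting material
2 | methacrolein (2-methylprop-2-enal) | CC(=C)C=O | starting material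
3 | (1S)-1-methylcyclohex-3-ene-1-carbaldehyde | C[C@@]1(C=O)CC=CCC1 | intermediate
4 | (3S)-3-methyl-7-oxabicyclo[4.1.0]heptane-3-carbaldehyde; both epoxide diastereomers; not isolated | C[C@@]1(C=O)CC2OC2CC1 | intermediate
5 | (3S)-3-methyl-7-oxabicyclo[4.1.0]heptan-3-yl formate; both epoxide diastereomers | C[C@@]1(OC=O)CC2OC2CC1 | intermediate
6 | (1S)-3,4-dihydroxy-1-methylcyclohexyl formate; diol diastereomers; not isolated | C[C@@]1(OC=O)CC(O)C(O)CC1 | intermediate
7 | (4S)-4-methylcyclohexane-1,2,4-triol; diol diastereomers | C[C@@]1(O)CC(O)C(O)CC1 | intermediate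
8 | (3S)-3-hydroxy-3-methylhexanedial; not isolated | O=CCC[C@](C)(O)CC=O | intermediate
9 | 2-[(2S)-5-hydroxy-2-methyloxolan-2-yl]acetaldehyde; lactol epimers | OC1CC[C@](C)(O1)CC=O | intermediate
10 | 2,5-dibromobenzene-1,4-diol (2,5-dibromohydroquinone) | Oc1cc(Br)c(O)cc1Br | starting material
11 | 1,4-dibromo-2,5-bis(methoxymethoxy)benzene | COCOc1cc(Br)c(OCOC)cc1Br | intermediate
12 | [4-bromo-2,5-bis(methoxymethoxy)phenyl]lithium; not isolated | [Li]c1cc(OCOC)c(Br)cc1OCOC | intermediate
13 | 1-[4-bromo-2,5-bis(methoxymethoxy)phenyl]-2-[(2S)-5-hydroxy-2-methyloxolan-2-yl]ethan-1-ol; carbinol and lactol epimers | OC1CC[C@](C)(O1)CC(O)c1cc(OCOC)c(Br)cc1OCOC | intermediate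
14 | isopropyltriphenylphosphonium iodide | CC(C)[P+](c1ccccc1)(c1ccccc1)c1ccccc1.[I-] | starting material
15 | isopropylidenetriphenylphosphorane; not isolated | CC(C)=P(c1ccccc1)(c1ccccc1)c1ccccc1 | intermediate
16 | (3S)-1-[4-bromo-2,5-bis(methoxymethoxy)phenyl]-3,7-dimethyloct-6-ene-1,3-diol; C1 epimers | CC(C)=CCC[C@](C)(O)CC(O)c1cc(OCOC)c(Br)cc1OCOC | intermediate
17 | (3S)-1-[4-bromo-2,5-bis(methoxymethoxy)phenyl]-3-hydroxy-3,7-dimethyloct-6-en-1-one | CC(C)=CCC[C@](C)(O)CC(=O)c1cc(OCOC)c(Br)cc1OCOC | intermediate
18 | (3S)-1-(4-bromo-2,5-dihydroxyphenyl)-3-hydroxy-3,7-dimethyloct-6-en-1-one | CC(C)=CCC[C@](C)(O)CC(=O)c1cc(O)c(Br)cc1O | target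

**Step count**

Total steps: 9. Longest linear sequence: 8 (steps 1, 2, 3, 4, 6, 7, 8, 9); step 5 is a one-step side branch that joins at step 6.

**Steps most likely to fail, with fallbacks**

Step 6. The lithium lactolate may open during the addition so that a second aryl group is delivered to C6, or the basic aryllithium may enolise the β-alkoxy aldehyde and trigger β-elimination of the ring oxygen. The fallback inverts the order of the two C–C bond formations so that the aryllithium never meets the lactol. Setting out from 9, NaBH4 (0.3 equiv, EtOH, −40 °C) should reduce the free C1 aldehyde faster than the closed lactol and give (5S)-5-(2-hydroxyethyl)-5-methyloxolan-2-ol F1. Wittig reaction of this lactol with ylide 15 (excess, THF, 0 °C to rt) should give (3S)-3,7-dimethyloct-6-ene-1,3-diol F2. TEMPO (cat.) with PhI(OAc)2 in CH2Cl2 oxidises only the primary alcohol and should give (3S)-3-hydroxy-3,7-dimethyloct-6-enal F3. Addition of aryllithium 12 (2.2 equiv, THF, −78 °C, the first equivalent deprotonating the tertiary hydroxyl) then gives 16, where the route is rejoined; steps 6 and 7 are replaced.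

Step 9. Before both acetals are gone, the acid may dehydrate the tertiary β-hydroxy ketone, after which the ortho phenol would close onto the enone, or it may protonate the trisubstituted alkene and let the tertiary hydroxyl cyclise onto it. The fallback carries the phenols as 1-ethoxyethyl acetals, which are cleaved by a far weaker acid. Setting out from 10, ethyl vinyl ether with PPTS (cat.) in CH2Cl2 should give 1,4-dibromo-2,5-bis(1-ethoxyethoxy)benzene F4. Exchange with n-BuLi (THF, −78 °C) gives [4-bromo-2,5-bis(1-ethoxyethoxy)phenyl]lithium F5, which is added in excess to 9 to give 1-[4-bromo-2,5-bis(1-ethoxyethoxy)phenyl]-2-[(2S)-5-hydroxy-2-methyloxolan-2-yl]ethan-1-ol F6. Wittig reaction with ylide 15 gives (3S)-1-[4-bromo-2,5-bis(1-ethoxyethoxy)phenyl]-3,7-dimethyloct-6-ene-1,3-diol F7, and MnO2 in CH2Cl2 (neutral, so the acetals survive) gives (3S)-1-[4-bromo-2,5-bis(1-ethoxyethoxy)phenyl]-3-hydroxy-3,7-dimethyloct-6-en-1-one F8. PPTS (cat.) in MeOH at rt then releases 18, where the route is rejoined.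

Step 7. The hindered isopropylidene ylide has to intercept a small equilibrium amount of open aldehyde from a dialkoxide, so the olefination may stall or give way to base-induced decomposition. The fallback builds the trisubstituted alkene in two easier stages. Setting out from 13, methylenetriphenylphosphorane F9 (from methyltriphenylphosphonium bromide and KOt-Bu, THF, 0 °C to rt, excess) is far less hindered and should give (3S)-1-[4-bromo-2,5-bis(methoxymethoxy)phenyl]-3-methylhept-6-ene-1,3-diol F10. Cross-metathesis with 2-methyl-2-butene (as co-solvent, CH2Cl2, 40 °C) under the second-generation Grubbs catalyst RuCl2(=CHPh)(PCy3)(H2IMes) then gives 16, where the route is rejoined.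

**Further compounds**

F1 | step 6 | (5S)-5-(2-hydroxyethyl)-5-methyloxolan-2-ol | OC1CC[C@](C)(O1)CCO
F2 | step 6 | (3S)-3,7-dimethyloct-6-ene-1,3-diol | CC(C)=CCC[C@](C)(O)CCO
F3 | step 6 | (3S)-3-hydroxy-3,7-dimethyloct-6-enal | CC(C)=CCC[C@](C)(O)CC=O
F4 | step 9 | 1,4-dibromo-2,5-bis(1-ethoxyethoxy)benzene | CCOC(C)Oc1cc(Br)c(OC(C)OCC)cc1Br
F5 | step 9 | [4-bromo-2,5-bis(1-ethoxyethoxy)phenyl]lithium | [Li]c1cc(OC(C)OCC)c(Br)cc1OC(C)OCC
F6 | step 9 | 1-[4-bromo-2,5-bis(1-ethoxyethoxy)phenyl]-2-[(2S)-5-hydroxy-2-methyloxolan-2-yl]ethan-1-ol | OC1CC[C@](C)(O1)CC(O)c1cc(OC(C)OCC)c(Br)cc1OC(C)OCC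
F7 | step 9 | (3S)-1-[4-bromo-2,5-bis(1-ethoxyethoxy)phenyl]-3,7-dimethyloct-6-ene-1,3-diol | CC(C)=CCC[C@](C)(O)CC(O)c1cc(OC(C)OCC)c(Br)cc1OC(C)OCC
F8 | step 9 | (3S)-1-[4-bromo-2,5-bis(1-ethoxyethoxy)phenyl]-3-hydroxy-3,7-dimethyloct-6-en-1-one | CC(C)=CCC[C@](C)(O)CC(=O)c1cc(OC(C)OCC)c(Br)cc1OC(C)OCC
F9 | step 7 | methylenetriphenylphosphorane | C=P(c1ccccc1)(c1ccccc1)c1ccccc1
F10 | step 7 | (3S)-1-[4-bromo-2,5-bis(methoxymethoxy)phenyl]-3-methylhept-6-ene-1,3-diol | C=CCC[C@](C)(O)CC(O)c1cc(OCOC)c(Br)cc1OCOC
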